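The reagent is what we book first in this flask: the single-handed free catalyst turns the racemate into left-handed and right-handed product, and we take it that each product uses one reagent.

| setting | delta | zeta | theta | flask |
|---|---|---|---|---|
| left-handed substrate | 0.33 M | 0.33 M | 0.33 M | 0.33 M |
| right-handed substrate | 0.33 M | 0.33 M | 0.33 M | 0.33 M |
| reagent | 0.33 M (fed, over 25 s) | 1.3 M (fed, over 25 s) | 0.66 M (fed, over 25 s) | 0.660 M (fed, over 25 s) |
| free catalyst | 3.3 mM | 3.3 mM | 4.9 mM | 3.3 mM |
| remark | run made earlier; the fed solution adds 0.10 times the starting volume | run made earlier; the fed solution adds 0.10 times the starting volume | run made earlier; the fed solution adds 0.10 times the starting volume | the fed solution adds 0.10 times the starting volume |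
| time |  |  |  | 8.0 min |

- delta (time / min: left-handed product / %, right-handed product / %, left-handed substrate / %): 0.417: 0, 0, 49; 0.667: 1, 4, 45; 1.33: 3, 7, 47; 2.50: 9, 14, 40; 5.00: 5, 25, 36
- zeta (time / min: left-handed product / %, right-handed product / %, left-handed substrate / %): 0.417: 5, 9, 49; 1.33: 11, 30, 33; 2.00: 19, 36, 30; 3.00: 23, 39, 20; 5.00: 27, 46, 19
- theta (time / min: left-handed product / %, right-handed product / %, left-handed substrate / %): 1.00: 11, 15, 38; 2.00: 16, 29, 33; 3.00: 20, 38, 27; 4.00: 22, 43, 23; 5.00: 22, 51, 20

(each reading ± 2 percentage points)

1. excess of left-handed product over right-handed product in the product at 25 s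
2. excess of left-handed product over right-handed product in the product at 8.0 min
3. part of the left-handed substrate and right-handed substrate charged together that has reacted at 8.0 min

- free catalyst is single-handed; left-handed substrate and right-handed substrate are mirror images of each other, charged as a racemate, each of them at the stated concentration
- charges are per starting volume, the dose included; the dosed solution carries all of it
- an excess is the difference of the two amounts in percent of their sum
- an excess is below zero if the other one leads

The equivalents, the reagent charge as a fraction of both substrates charged together, come to E = 1.00. With X the reacted fraction of both substrates: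

unconsumed reagent, as a fraction of its charge = 1 − X/E

Turn the question round: for the reagent to be the limiting reagent, E must lie below 1, and X then has the ceiling E. Delta stands on that side, with E = 0.500, and its reading of 30.0% at 5.00 min leaves 40.0% by the balance. This flask stands on the boundary, so its ceiling is the whole pair.

Theta has the same E and reads 73.0% at 5.00 min. This flask's catalyst charge times time is 1.08 times theta's, so we expect about that reading here, with 27.0% of the reagent unconsumed.

The forecast gave excesses of −35% and −26% and a reacted part of 62%, reasoning that the reagent “depletes as it reacts”.

The flask gives −42.1% at 25 s, −37.5% at 8.0 min, and 66.8% reacted, below our theta reading.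

    free catalyst + left-handed substrate ⇌ catalyst intermediate A (K = 2.74 M⁻¹, k = 160 M⁻¹ s⁻¹)
    free catalyst + right-handed substrate ⇌ catalyst intermediate B (K = 27.0 M⁻¹, k = 49.6 M⁻¹ s⁻¹)
    reagent + catalyst intermediate A → free catalyst + left-handed product (k = 6.57 M⁻¹ s⁻¹)
    reagent + catalyst intermediate B → free catalyst + right-handed product (k = 2.18 M⁻¹ s⁻¹)
    reagent + free catalyst → spent catalyst (k = 0.0549 M⁻¹ s⁻¹)
    reagent ⇌ dormant form (K = 0.650, k = 0.0536 s⁻¹)
    left-handed substrate ⇌ right-handed substrate (k = 0.00459 s⁻¹)

The balance now leaves 33.2% of the reagent unconsumed in this flask, but 20% stands free at 8.00 min; the dormant form holds the other 13.1% of the charge. The right-handed product leads in this flask at 8.0 min mainly because catalyst intermediate A goes back to free catalyst and left-handed substrate: the run with that return taken away gives an excess of 70.6% at that time, against −37.5% with it.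

In the neighbour with 1.1 M of reagent, E = 1.67, so the whole pair needs 60.0% of the charge. It reacts 75.3%, so the balance gives 54.8% unconsumed, which stands as 33% free and 21.5% dormant.

The numbers in the tables were generated by integration for an exercise, and the scatter is random.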